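**Retrosynthetic overview**

1. Target 17 ⇒ (3S)-peroxyhemiketal 16 by acid-catalysed OH→OMe exchange at C6 (thermodynamic: OMe axial, cis to the C3 side chain).
2. 16 ⇒ acyclic 6-oxo-2-enoate 14 + H2O2: both C–O bonds of the 1,2-dioxane (the only ring, formed last) come from one catalytic asymmetric perhydrate/peroxy-Michael cascade that sets C3.
3. 14 ⇒ bromoalkyne 9 + undeca-1,10-diyne 12: hydrozirconation/Pd coupling builds the (E)-enyne without alkyne protection.
4. 9 ⇒ hex-5-ynenitrile 1 + acetal Grignard reagent (ketone), then Wittig (enoate) and alkyne bromination; 12 ⇒ 1,7-dibromoheptane + lithium acetylide.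

Target as read from the SMILES: methyl 2-[(3S,6R)-6-[(6E)-hexadec-6-ene-4,15-diyn-1-yl]-6-methoxy-1,2-dioxan-3-yl]acetate, with OMe at C6 cis to CH2CO2Me at C3.

Assumption: the sense of induction of the squaramide catalyst in step 6 must be confirmed by experiment; the quinine-derived catalyst is written, and its quinidine-derived pseudo-enantiomer is used if the (3R) ring forms.

**Route**

Step 1
Reactants: 1 hex-5-ynenitrile; 2 2-(2-bromoethyl)-1,3-dioxolane
Product: 6 4-oxonon-8-ynal, via Grignard reagent 3 (not isolated), via magnesium ketimide 4 (not isolated), via keto acetal 5 (not isolated)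
Conditions: 2 (2.5 equiv), Mg, THF, 25–30 °C; then 1 (1.0 equiv), CuBr·SMe2 (5 mol%), 0 °C → rt; then 2 M HCl, THF, rt, 12 h
Reagents that add atoms: water, O
Why: Grignard addition to a nitrile stops at the magnesium ketimide (the first equivalent of 3 only removes the alkyne C–H), and aqueous HCl then hydrolyses both the ketimine and the dioxolane to the 1,4-keto aldehyde; no stereocentre is formed.

Step 2
Reactants: 6 4-oxonon-8-ynal; 7 methyl (triphenylphosphoranylidene)acetate
Product: 8 methyl (2E)-6-oxoundec-2-en-10-ynoate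
Conditions: 7 (1.1 equiv), CH2Cl2, 0 °C → rt, 12 h
Reagents that add atoms: none
Why: Wittig olefination with a stabilised ylide reacts at the aldehyde and not at the ketone and gives the (E)-enoate with high selectivity.

Step 3
Reactants: 8 methyl (2E)-6-oxoundec-2-en-10-ynoate
Product: 9 methyl (2E)-11-bromo-6-oxoundec-2-en-10-ynoate
Conditions: NBS (1.15 equiv), AgNO3 (10 mol%), acetone, rt, dark, 2 h
Reagents that add atoms: N-bromosuccinimide, O=C1CCC(=O)N1Br
Why: Silver-catalysed electrophilic bromination of a terminal alkyne (via the silver acetylide) is selective for the C(sp)–H bond and leaves the ketone and the electron-poor enoate alone.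

Step 4
Reactants: 10 1,7-dibromoheptane; 11 lithium acetylide–ethylenediamine complex
Product: 12 undeca-1,10-diyne
Conditions: 11 (2.6 equiv), DMSO, 15 °C → rt, 4 h
Reagents that add atoms: none
Why: Double SN2 alkylation of lithium acetylide by a primary dibromide in DMSO is a standard route to α,ω-diynes, and the ethylenediamine complex at room temperature does not isomerise the triple bonds.

Step 5
Reactants: 12 undeca-1,10-diyne; 9 methyl (2E)-11-bromo-6-oxoundec-2-en-10-ynoate
Product: 14 methyl (2E,12E)-6-oxodocosa-2,12-dien-10,21-diynoate, via alkenylzirconocene chloride 13 (not isolated)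
Conditions: 12 (4 equiv), Cp2Zr(H)Cl (1.3 equiv), THF, rt, 1 h; then ZnCl2 (1.3 equiv), Pd(PPh3)4 (5 mol%), 9 (1.0 equiv), 0 °C → rt
Reagents that add atoms: none
Why: Syn hydrozirconation of one end of the excess symmetric diyne puts zirconium on the terminal carbon and fixes the (E)-alkene, and Negishi-type Pd-catalysed coupling through the alkenylzinc with the bromoalkyne goes with retention, so the free terminal alkyne is a bystander because no copper acetylide chemistry is involved and all Zr–H is consumed before the ketone is added.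

Step 6
Reactants: 14 methyl (2E,12E)-6-oxodocosa-2,12-dien-10,21-diynoate
Product: 16 methyl 2-[(3S)-6-[(6E)-hexadec-6-ene-4,15-diyn-1-yl]-6-hydroxy-1,2-dioxan-3-yl]acetate, via ketone perhydrate 15 (not isolated)
Conditions: H2O2 (50% aq, 3 equiv), quinine-derived squaramide 3-{[3,5-bis(trifluoromethyl)phenyl]amino}-4-{[(8α,9S)-6'-methoxycinchonan-9-yl]amino}cyclobut-3-ene-1,2-dione (10 mol%), MTBE, 0 °C, 24–48 h
Reagents that add atoms: hydrogen peroxide, OO
Why: Proposed new method: a catalytic enantioselective perhydrate formation/intramolecular peroxy-Michael cascade run as a dynamic kinetic resolution, in which H2O2 adds reversibly to the ketone to give the racemic, fast-interconverting gem-hydroxy hydroperoxide 15, the quinuclidine nitrogen of the catalyst (conjugate acid pKa about 11) deprotonates the OOH group (pKa about 12) while the squaramide N–H pair binds the ester carbonyl of the (E)-enoate, the peroxide anion closes 6-exo-trig on one enantioface of C3 and the quinuclidinium protonates the ester enolate before it can expel alkoxide to an epoxide, which sets (3S) and forms the ring while C6 stays labile through ring–chain tautomerism until step 7; a squaramide is chosen because thioureas are oxidised by H2O2, and slow N-oxidation of the quinuclidine is countered by low temperature and catalyst loading; the closest known reaction types are the racemic amine-mediated cyclisation of α-alkoxy hydroperoxides onto enoates to 1,2-dioxanes, bifunctional-catalyst hemiacetal/oxa-Michael cascades and the cinchona-amine asymmetric hydroperoxidation of enones.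

Step 7
Reactants: 16 methyl 2-[(3S)-6-[(6E)-hexadec-6-ene-4,15-diyn-1-yl]-6-hydroxy-1,2-dioxan-3-yl]acetate
Product: 17 methyl 2-[(3S,6R)-6-[(6E)-hexadec-6-ene-4,15-diyn-1-yl]-6-methoxy-1,2-dioxan-3-yl]acetate
Conditions: MeOH, TsOH·H2O (10 mol%), rt, 6 h; minor C6 epimer resubjected
Reagents that add atoms: methanol, CO
Why: Acid-catalysed peroxyketalisation (OH→OMe exchange through the ring peroxycarbenium ion) is reversible, so C6 settles under thermodynamic control with OMe axial (anomeric effect) and both carbon chains equatorial, which is OMe cis to the C3 side chain, i.e. (6R), while C3 is untouched because no base is present.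

**Compound list**

1 | hex-5-ynenitrile | N#CCCCC#C | starting material
2 | 2-(2-bromoethyl)-1,3-dioxolane | BrCCC1OCCO1 | starting material
3 | [2-(1,3-dioxolan-2-yl)ethyl]magnesium bromide | Br[Mg]CCC1OCCO1 | intermediate
4 | bromomagnesium ketimide of 1-(1,3-dioxolan-2-yl)oct-7-yn-3-one, alkyne as its bromomagnesium acetylide | Br[Mg]C#CCCCC(=N[Mg]Br)CCC1OCCO1 | intermediate
5 | 1-(1,3-dioxolan-2-yl)oct-7-yn-3-one | C#CCCCC(=O)CCC1OCCO1 | intermediate
6 | 4-oxonon-8-ynal | C#CCCCC(=O)CCC=O | intermediate
7 | methyl (triphenylphosphoranylidene)acetate | COC(=O)C=P(c1ccccc1)(c1ccccc1)c1ccccc1 | starting material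
8 | methyl (2E)-6-oxoundec-2-en-10-ynoate | C#CCCCC(=O)CC/C=C/C(=O)OC | intermediate
9 | methyl (2E)-11-bromo-6-oxoundec-2-en-10-ynoate | BrC#CCCCC(=O)CC/C=C/C(=O)OC | intermediate
10 | 1,7-dibromoheptane | BrCCCCCCCBr | starting material
11 | lithium acetylide–ethylenediamine complex | [Li+].[C-]#C.NCCN | starting material
12 | undeca-1,10-diyne | C#CCCCCCCCC#C | intermediate
13 | chlorobis(cyclopentadienyl)[(1E)-undec-1-en-10-yn-1-yl]zirconium (cyclopentadienyl rings drawn sigma-bonded) | C#CCCCCCCC/C=C/[Zr](Cl)(C1C=CC=C1)C1C=CC=C1 | intermediate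
14 | methyl (2E,12E)-6-oxodocosa-2,12-dien-10,21-diynoate | C#CCCCCCCC/C=C/C#CCCCC(=O)CC/C=C/C(=O)OC | intermediate
15 | methyl (2E,12E)-6-hydroperoxy-6-hydroxydocosa-2,12-dien-10,21-diynoate (racemic at C6, equilibrating) | C#CCCCCCCC/C=C/C#CCCCC(O)(OO)CC/C=C/C(=O)OC | intermediate
16 | methyl 2-[(3S)-6-[(6E)-hexadec-6-ene-4,15-diyn-1-yl]-6-hydroxy-1,2-dioxan-3-yl]acetate (C6 epimers in equilibrium) | C#CCCCCCCC/C=C/C#CCCCC1(O)CC[C@@H](CC(=O)OC)OO1 | intermediate
17 | methyl 2-[(3S,6R)-6-[(6E)-hexadec-6-ene-4,15-diyn-1-yl]-6-methoxy-1,2-dioxan-3-yl]acetate | C#CCCCCCCC/C=C/C#CCCC[C@]1(OC)CC[C@@H](CC(=O)OC)OO1 | target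

**Count and risks**

Total step count: 7. Longest linear sequence: 6 steps (1, 2, 3, 5, 6, 7). The O–O bond is made last, so it never meets the Grignard reagent, zirconium, zinc or palladium.

Steps most likely to fail:

Step 6 (the proposed new step; risks are low enantioselectivity, catalyst N-oxidation and competing epoxidation of the enoate). The fallback uses known chemistry, sets out from 14 and comes back to the route at 17. Compound 14 is treated with urea–hydrogen peroxide and catalytic Sc(OTf)3 in MeOH to give the racemic α-methoxy hydroperoxide methyl (2E,12E)-6-hydroperoxy-6-methoxydocosa-2,12-dien-10,21-diynoate F1. Et2NH in CF3CH2OH closes it by peroxy-Michael addition, and TsOH in MeOH equilibrates C6, giving the racemic cis peroxyketal methyl 2-[(3RS,6SR)-6-[(6E)-hexadec-6-ene-4,15-diyn-1-yl]-6-methoxy-1,2-dioxan-3-yl]acetate F2. Preparative HPLC on a chiral stationary phase (amylose tris(3,5-dimethylphenylcarbamate)) then separates 17 from its enantiomer, methyl 2-[(3R,6S)-6-[(6E)-hexadec-6-ene-4,15-diyn-1-yl]-6-methoxy-1,2-dioxan-3-yl]acetate F3, which is discarded.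

Step 5 (risks are statistical mono-hydrozirconation and homocoupling of the bromoalkyne). The fallback reverses the polarity of the enyne coupling, sets out from 12 and 8 and comes back at 14; step 3 is then not needed. Excess 12 is hydrozirconated with Cp2Zr(H)Cl and quenched with I2 to give (1E)-1-iodoundec-1-en-10-yne F4. LiN(SiMe3)2 and Me3SiCl in THF at −78 °C cap the alkyne to give trimethyl[(10E)-11-iodoundec-10-en-1-yn-1-yl]silane F5. Sonogashira coupling of F5 with the terminal alkyne 8 (Pd(PPh3)2Cl2, CuI, Et3N, rt) gives methyl (2E,12E)-6-oxo-22-(trimethylsilyl)docosa-2,12-dien-10,21-diynoate F6, and Bu4NF buffered with AcOH in THF at 0 °C removes the silyl group to give 14.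

Step 1 (risks are α-deprotonation of the nitrile, thermal lability of the acetal Grignard reagent, and aldol or furan formation from the 1,4-keto aldehyde during hydrolysis). The fallback replaces nitrile addition by aldehyde addition and oxidation, sets out from 1 and comes back at 5. Reduction of 1 with i-Bu2AlH (CH2Cl2, −78 °C, then aqueous HCl) gives hex-5-ynal F7. Addition of Grignard reagent 3 gives 1-(1,3-dioxolan-2-yl)oct-7-yn-3-ol F8, and Dess–Martin oxidation gives the keto acetal 5, which is isolated and hydrolysed to 6 under milder, separately controlled conditions.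

**Further compounds**

F1 | step 6 | methyl (2E,12E)-6-hydroperoxy-6-methoxydocosa-2,12-dien-10,21-diynoate (racemic) | C#CCCCCCCC/C=C/C#CCCCC(OC)(OO)CC/C=C/C(=O)OC
F2 | step 6 | methyl 2-[(3RS,6SR)-6-[(6E)-hexadec-6-ene-4,15-diyn-1-yl]-6-methoxy-1,2-dioxan-3-yl]acetate (racemic cis; ring drawn without descriptors) | C#CCCCCCCC/C=C/C#CCCCC1(OC)CCC(CC(=O)OC)OO1
F3 | step 6 | methyl 2-[(3R,6S)-6-[(6E)-hexadec-6-ene-4,15-diyn-1-yl]-6-methoxy-1,2-dioxan-3-yl]acetate | C#CCCCCCCC/C=C/C#CCCC[C@@]1(OC)CC[C@H](CC(=O)OC)OO1
F4 | step 5 | (1E)-1-iodoundec-1-en-10-yne | C#CCCCCCCC/C=C/I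
F5 | step 5 | trimethyl[(10E)-11-iodoundec-10-en-1-yn-1-yl]silane | C[Si](C)(C)C#CCCCCCCC/C=C/I
F6 | step 5 | methyl (2E,12E)-6-oxo-22-(trimethylsilyl)docosa-2,12-dien-10,21-diynoate | C[Si](C)(C)C#CCCCCCCC/C=C/C#CCCCC(=O)CC/C=C/C(=O)OC
F7 | step 1 | hex-5-ynal | C#CCCCC=O
F8 | step 1 | 1-(1,3-dioxolan-2-yl)oct-7-yn-3-ol (racemic) | C#CCCCC(O)CCC1OCCO1
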